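Ring A is cut at C3–C4 and C5–C6, the two bonds that a [4+2] cycloaddition makes when a 2-prenyl vinyl isopropyl ketone meets a 1,1,3-trioxygenated pentadiene. The step exploits the quaternary C4 of ring A, which carries prenyl and isobutyryl between ring carbons C3 and C5, and the oxygens at C1 and C3. One catalytic enantioselective Diels–Alder reaction closes ring A and sets C4, the only stereocentre. The precursors are the α-methylene ketone 6 and the ketene-acetal silyl dienol ether 10; the adduct unravels to a C3 ethyl enol ether with a free C1 ketone. C5 is then oxygenated, and C2 is linked to ring B through a methylene.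

Key step: step 5

Remark 1: the target is handled as the drawn enol tautomer; ring A is numbered C1 (carbonyl), C2 (bears the bridge), C3, C4 (quaternary), C5, C6 (bears methyl) throughout, and the spatial arrangement at C4 is the same in every compound although its CIP letter changes with the neighbours (R in 11 and 18, S elsewhere).

Remark 2: the diene carries a diethyl ketene acetal terminus and a triisopropylsilyl enol ether, so that the cycloadduct collapses to a single vinylogous ester (ethoxy on C3, ketone at C1) and silyl transfer to the catalyst is slowed; a bis-trimethylsilyl β-keto ester diene would give the free 1,3-dione, whose two oxygens cannot be differentiated for the later C5–C6 desaturation.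

Remark 3: the enantiomer of the catalyst in step 5 is chosen so that the (4S) product is formed; the facial sense is to be verified on 12.

Step 1
Reactants: 1 3-methylbutan-2-one; 2 1-bromo-3-methylbut-2-ene
Product: 3 2,7-dimethyloct-6-en-3-one
Conditions: LiN(i-Pr)2, THF, −78 °C; then 2, −78 → 0 °C
Reagents that add atoms: none
Why: Kinetic deprotonation by the hindered amide occurs at the methyl group and the lithium enolate is alkylated by the allylic bromide at its primary carbon (SN2 enolate alkylation).

Step 2
Reactants: 3 2,7-dimethyloct-6-en-3-one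
Product: 6 2,7-dimethyl-4-methylideneoct-6-en-3-one, via Mannich base 4 (not isolated), via ammonium iodide 5 (not isolated)
Conditions: LiN(i-Pr)2, THF, −78 °C; CH2=NMe2+ I−, −78 °C → rt; MeI, rt; then aq. NaHCO3, rt
Reagents that add atoms: dimethylmethylideneammonium iodide (Eschenmoser's salt), C=[N+](C)C.[I-]
Why: The amide base removes a methylene proton in preference to the isopropyl methine, the enolate is aminomethylated by the preformed iminium salt (Mannich reaction), and N-methylation followed by base-induced β-elimination of trimethylamine gives the 1,1-disubstituted enone, which is used at once because such enones dimerise on storage.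

Step 3
Reactants: 7 1,1-diethoxyethene; 8 propanoyl chloride
Product: 9 1,1-diethoxypent-1-en-3-one
Conditions: 7 (2.2 equiv), Et2O, 0 °C → rt
Reagents that add atoms: none
Why: C-Acylation of the strongly nucleophilic ketene acetal gives a dialkoxycarbenium ion that loses a proton to a second equivalent of 7, which is consumed as the hydrogen chloride scavenger, leaving the push–pull acylketene acetal (acylation of a ketene acetal).

Step 4
Reactants: 9 1,1-diethoxypent-1-en-3-one
Product: 10 (3Z)-1,1-diethoxy-3-[tri(propan-2-yl)silyloxy]penta-1,3-diene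
Conditions: i-Pr3SiOTf, Et3N, Et2O, 0 °C → rt
Reagents that add atoms: triisopropylsilyl trifluoromethanesulfonate, CC(C)[Si](OS(=O)(=O)C(F)(F)F)(C(C)C)C(C)C
Why: Soft enolisation, in which O-silylation of the electron-rich carbonyl is followed by deprotonation of the only enolisable position (the ethyl CH2), gives the silyl dienol ether with the usual Z enol ether geometry that places the methyl group on the outside of the diene.

Step 5
Reactants: 6 2,7-dimethyl-4-methylideneoct-6-en-3-one; 10 (3Z)-1,1-diethoxy-3-[tri(propan-2-yl)silyloxy]penta-1,3-diene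
Product: 12 (4S)-3-ethoxy-6-methyl-4-(3-methylbut-2-en-1-yl)-4-(2-methylpropanoyl)cyclohex-2-en-1-one (C6 epimers; the C3 ethyl enol ether of 4-isobutyryl-6-methyl-4-prenylcyclohexane-1,3-dione), via ketal cycloadduct 11 (not isolated)
Conditions: B-(o-tolyl)-diphenylprolinol oxazaborolidine (20 mol%; enantiomer chosen for the drawn C4 configuration), HN(SO2CF3)2 (17 mol%), CH2Cl2, −78 °C; then 1 M HCl, THF, 0 °C
Reagents that add atoms: none
Why: The protonated oxazaborolidine binds the ketone oxygen of 6 and lowers its LUMO; the methyl-bearing terminus of 10 then bonds to the CH2 terminus (C5–C6) slightly ahead of the bond between the ketene-acetal carbon and the α-carbon (C3–C4) in one asynchronous suprafacial [4+2] event, and acid work-up turns the ketal and silyl enol ether of 11 into the vinylogous ester 12 with loss of ethanol and silanol. The closest known reaction type is the cationic oxazaborolidine-catalysed enantioselective Diels–Alder reaction of 2-substituted acroleins and enones with alkoxy- and siloxy-dienes that creates quaternary α-carbonyl stereocentres. Ring A is closed by the intermolecular cycloaddition itself, both ring bonds being formed through a six-membered transition state. C4 is set by the catalyst, whose aryl groups screen one face of the boron-bound 1,1-disubstituted alkene so that the diene adds to the open face, while C6 forms as an epimer mixture that is irrelevant because it becomes sp2 in step 6. The step needs regiocontrol, secured by the three oxygen donors of 10 that all polarise the diene towards its methyl-bearing terminus and pair it with the enone β-carbon, and chemoselectivity over the unactivated prenyl alkene, which is not a dienophile. It also needs suppression of achiral silyl-cation catalysis, for which the bulky triisopropylsilyl group is chosen.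

Step 6
Reactants: 12 (4S)-3-ethoxy-6-methyl-4-(3-methylbut-2-en-1-yl)-4-(2-methylpropanoyl)cyclohex-2-en-1-one
Product: 14 (4S)-3-ethoxy-6-methyl-4-(3-methylbut-2-en-1-yl)-4-(2-methylpropanoyl)cyclohexa-2,5-dien-1-one, via silyl dienol ether 13 (not isolated)
Conditions: LiN(i-Pr)2, THF, −78 °C; Me3SiCl, −78 → 0 °C; then Pd(OAc)2 (1.1 equiv), MeCN, rt
Reagents that add atoms: none
Why: In this Saegusa–Ito oxidation the amide base deprotonates C6, the only ring position α to the C1 carbonyl, faster than the isobutyryl methine shielded by quaternary C4, and the trapped silyl dienol ether is palladated at C6 and loses a C5 hydrogen by β-hydride elimination to give the cross-conjugated dienone, in which C6 is no longer stereogenic.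

Step 7
Reactants: 14 (4S)-3-ethoxy-6-methyl-4-(3-methylbut-2-en-1-yl)-4-(2-methylpropanoyl)cyclohexa-2,5-dien-1-one
Product: 16 (4S)-3-ethoxy-5-hydroxy-6-methyl-4-(3-methylbut-2-en-1-yl)-4-(2-methylpropanoyl)cyclohex-2-en-1-one (C5 and C6 diastereomers), via C5 boronate 15 (not isolated)
Conditions: B2pin2, CuCl (5 mol%), DPEphos (5 mol%), NaOt-Bu (8 mol%), MeOH (2 equiv), THF, 0 °C → rt; then NaBO3·4H2O, THF/H2O, 0 °C → rt
Reagents that add atoms: sodium perborate tetrahydrate (NaBO3·4H2O, supplies the C5 oxygen), [Na+].[O-]OB=O
Why: In this copper-catalysed conjugate borylation the boryl–copper species adds to C5, the β-carbon of the only enone arm not deactivated by the ethoxy group, and perborate oxidation of the C–B bond under near-neutral conditions gives the β-hydroxy ketone, the new C5 and C6 centres being inconsequential because both become sp2.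

Step 8
Reactants: 16 (4S)-3-ethoxy-5-hydroxy-6-methyl-4-(3-methylbut-2-en-1-yl)-4-(2-methylpropanoyl)cyclohex-2-en-1-one
Product: 17 (4S)-3-ethoxy-5-hydroxy-6-methyl-4-(3-methylbut-2-en-1-yl)-4-(2-methylpropanoyl)cyclohexa-2,5-dien-1-one (enol form of the C1/C5 diketone)
Conditions: Dess–Martin periodinane, pyridine, CH2Cl2, 0 °C → rt
Reagents that add atoms: none
Why: Dess–Martin oxidation of the secondary alcohol gives the C1/C5 diketone, which enolises across the methyl-bearing C6, while the ethyl enol ether keeps C2 from being oxidised as a free 1,3-dione would be.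

Step 9
Reactants: 17 (4S)-3-ethoxy-5-hydroxy-6-methyl-4-(3-methylbut-2-en-1-yl)-4-(2-methylpropanoyl)cyclohexa-2,5-dien-1-one
Product: 18 (4R)-3,5-dihydroxy-6-methyl-4-(3-methylbut-2-en-1-yl)-4-(2-methylpropanoyl)cyclohexa-2,5-dien-1-one (enolised ring A trione with C2 unsubstituted)
Conditions: 1 M HCl, THF, 0 °C → rt
Reagents that add atoms: water, O
Why: Acid-catalysed hydrolysis of the vinylogous ester (addition of water at C3 and loss of ethanol) is fast for the enol ether of a β-triketone and runs in dilute acid at room temperature, where the trisubstituted prenyl alkene is not protonated.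

Step 10
Reactants: 19 1-(2,4,6-trihydroxyphenyl)-2-methylpropan-1-one; 2 1-bromo-3-methylbut-2-ene
Product: 20 2-methyl-1-[2,4,6-trihydroxy-3-(3-methylbut-2-en-1-yl)phenyl]propan-1-one
Conditions: 2 (1.0 equiv), 10% aq. KOH, 0 °C
Reagents that add atoms: none
Why: The ambident phloroglucinolate is alkylated on carbon by the soft allylic bromide in water (C-prenylation of an acylphloroglucinol), and limiting the bromide favours the mono-prenyl compound, which is separated from doubly alkylated material.

Step 11
Reactants: 20 2-methyl-1-[2,4,6-trihydroxy-3-(3-methylbut-2-en-1-yl)phenyl]propan-1-one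
Product: 21 1-{3-[(dimethylamino)methyl]-2,4,6-trihydroxy-5-(3-methylbut-2-en-1-yl)phenyl}-2-methylpropan-1-one
Conditions: Me2NH (40% aq.), HCHO (37% aq.), EtOH, 0 °C → rt
Reagents that add atoms: formaldehyde, C=O; dimethylamine, CNC
Why: The phenolic Mannich reaction takes place at the only unsubstituted ring carbon of 20, which is activated by two ortho oxygens and one para oxygen.

Step 12
Reactants: 18 (4R)-3,5-dihydroxy-6-methyl-4-(3-methylbut-2-en-1-yl)-4-(2-methylpropanoyl)cyclohexa-2,5-dien-1-one; 21 1-{3-[(dimethylamino)methyl]-2,4,6-trihydroxy-5-(3-methylbut-2-en-1-yl)phenyl}-2-methylpropan-1-one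
Product: 23 (4S)-3,5-dihydroxy-6-methyl-4-(3-methylbut-2-en-1-yl)-4-(2-methylpropanoyl)-2-{[2,4,6-trihydroxy-3-(3-methylbut-2-en-1-yl)-5-(2-methylpropanoyl)phenyl]methyl}cyclohexa-2,5-dien-1-one, via ortho-quinone methide 22 (not isolated)
Conditions: 1,4-dioxane, 80 °C, N2 sweep
Reagents that add atoms: none
Why: The acidic trione protonates the benzylic amine, dimethylamine is expelled to give the ortho-quinone methide, and C2 of 18 adds to its methylidene carbon in a Michael addition that rearomatises ring B (Mannich-base alkylation through an ortho-quinone methide), addition at the methyl-bearing C6 being reversible whereas the C2 adduct is held by enolisation, and C4 being untouched.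

Compound list
1 | 3-methylbutan-2-one | CC(C)C(C)=O | starting material
2 | 1-bromo-3-methylbut-2-ene (prenyl bromide) | CC(C)=CCBr | starting material
3 | 2,7-dimethyloct-6-en-3-one | CC(C)C(=O)CCC=C(C)C | intermediate
4 | 4-[(dimethylamino)methyl]-2,7-dimethyloct-6-en-3-one (racemic) | CC(C)C(=O)C(CN(C)C)CC=C(C)C | intermediate
5 | trimethyl[5-methyl-2-(2-methylpropanoyl)hex-4-en-1-yl]ammonium iodide (racemic) | CC(C)C(=O)C(C[N+](C)(C)C)CC=C(C)C.[I-] | intermediate
6 | 2,7-dimethyl-4-methylideneoct-6-en-3-one | C=C(CC=C(C)C)C(=O)C(C)C | intermediate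
7 | 1,1-diethoxyethene | C=C(OCC)OCC | starting material
8 | propanoyl chloride | CCC(=O)Cl | starting material
9 | 1,1-diethoxypent-1-en-3-one | CCC(=O)C=C(OCC)OCC | intermediate
10 | (3Z)-1,1-diethoxy-3-[tri(propan-2-yl)silyloxy]penta-1,3-diene | CCOC(OCC)=C/C(O[Si](C(C)C)(C(C)C)C(C)C)=C/C | intermediate
11 | 1-[(1R)-2,2-diethoxy-5-methyl-1-(3-methylbut-2-en-1-yl)-4-[tri(propan-2-yl)silyloxy]cyclohex-3-en-1-yl]-2-methylpropan-1-one (methyl epimers) | CC(C)[Si](C(C)C)(C(C)C)OC1=CC(OCC)(OCC)[C@@](CC=C(C)C)(C(=O)C(C)C)CC1C | intermediate
12 | (4S)-3-ethoxy-6-methyl-4-(3-methylbut-2-en-1-yl)-4-(2-methylpropanoyl)cyclohex-2-en-1-one (C6 epimers) | O=C1C=C(OCC)[C@@](CC=C(C)C)(C(=O)C(C)C)CC1C | intermediate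
13 | 1-[(1S)-2-ethoxy-5-methyl-1-(3-methylbut-2-en-1-yl)-4-(trimethylsilyloxy)cyclohexa-2,4-dien-1-yl]-2-methylpropan-1-one | C[Si](C)(C)OC=1C=C(OCC)[C@@](CC=C(C)C)(C(=O)C(C)C)CC=1C | intermediate
14 | (4S)-3-ethoxy-6-methyl-4-(3-methylbut-2-en-1-yl)-4-(2-methylpropanoyl)cyclohexa-2,5-dien-1-one | O=C1C=C(OCC)[C@@](CC=C(C)C)(C(=O)C(C)C)C=C1C | intermediate
15 | (4S)-3-ethoxy-6-methyl-4-(3-methylbut-2-en-1-yl)-4-(2-methylpropanoyl)-5-(4,4,5,5-tetramethyl-1,3,2-dioxaborolan-2-yl)cyclohex-2-en-1-one (C5 and C6 diastereomers) | O=C1C=C(OCC)[C@@](CC=C(C)C)(C(=O)C(C)C)C(B2OC(C)(C)C(C)(C)O2)C1C | intermediate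
16 | (4S)-3-ethoxy-5-hydroxy-6-methyl-4-(3-methylbut-2-en-1-yl)-4-(2-methylpropanoyl)cyclohex-2-en-1-one (C5 and C6 diastereomers) | O=C1C=C(OCC)[C@@](CC=C(C)C)(C(=O)C(C)C)C(O)C1C | intermediate
17 | (4S)-3-ethoxy-5-hydroxy-6-methyl-4-(3-methylbut-2-en-1-yl)-4-(2-methylpropanoyl)cyclohexa-2,5-dien-1-one | O=C1C=C(OCC)[C@@](CC=C(C)C)(C(=O)C(C)C)C(O)=C1C | intermediate
18 | (4R)-3,5-dihydroxy-6-methyl-4-(3-methylbut-2-en-1-yl)-4-(2-methylpropanoyl)cyclohexa-2,5-dien-1-one | O=C1C=C(O)[C@@](CC=C(C)C)(C(=O)C(C)C)C(O)=C1C | intermediate
19 | 1-(2,4,6-trihydroxyphenyl)-2-methylpropan-1-one | CC(C)C(=O)c1c(O)cc(O)cc1O | starting material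
20 | 2-methyl-1-[2,4,6-trihydroxy-3-(3-methylbut-2-en-1-yl)phenyl]propan-1-one | CC(C)C(=O)c1c(O)cc(O)c(CC=C(C)C)c1O | intermediate
21 | 1-{3-[(dimethylamino)methyl]-2,4,6-trihydroxy-5-(3-methylbut-2-en-1-yl)phenyl}-2-methylpropan-1-one | CC(C)C(=O)c1c(O)c(CN(C)C)c(O)c(CC=C(C)C)c1O | intermediate
22 | 3,5-dihydroxy-6-methylidene-4-(3-methylbut-2-en-1-yl)-2-(2-methylpropanoyl)cyclohexa-2,4-dien-1-one | C=C1C(=O)C(C(=O)C(C)C)=C(O)C(CC=C(C)C)=C1O | intermediate
23 | (4S)-3,5-dihydroxy-6-methyl-4-(3-methylbut-2-en-1-yl)-4-(2-methylpropanoyl)-2-{[2,4,6-trihydroxy-3-(3-methylbut-2-en-1-yl)-5-(2-methylpropanoyl)phenyl]methyl}cyclohexa-2,5-dien-1-one | CC(C)=CCc1c(O)c(CC2=C(O)[C@@](CC=C(C)C)(C(=O)C(C)C)C(O)=C(C)C2=O)c(O)c(C(=O)C(C)C)c1O | target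

Total step count: 12. Longest linear sequence: 8 steps (steps 1, 2, 5, 6, 7, 8, 9, 12, from 3-methylbutan-2-one).

Steps most likely to fail

Step 5. The enone has neither a formyl hydrogen nor an α-vinyl hydrogen to organise its binding to the catalyst, so facial discrimination may be weak. Silyl transfer from the diene may also open an achiral stepwise Michael pathway, and the enone may react as a heterodiene with the electron-rich alkene of 10. The fallback moves the asymmetric cycloaddition to the aldehyde series and builds the isopropyl ketone afterwards. It sets out from diene 10 and comes back at 12. Commercial 5-methylhex-4-enal is α-methylenated with aqueous formaldehyde and pyrrolidinium propionate to 5-methyl-2-methylidenehex-4-enal F1. This 2-substituted acrolein, the dienophile class for which the protonated oxazaborolidine is best established, undergoes the same cycloaddition with 10, in this case using (S)-B-(o-tolyl)-diphenylprolinol oxazaborolidine, to give the ketal cycloadduct aldehyde F2. Acid work-up hydrolyses it to the vinylogous ester aldehyde F3. Addition of i-PrMgCl/CeCl3 at −78 °C to the formyl group, in preference to the vinylogous ester carbonyl, gives the carbinol F4, and Dess–Martin oxidation of F4 gives 12.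

Step 7. Addition of the boryl–copper species to C5 may be slow, because C5 is flanked by quaternary C4 and the methylated C6. The alkoxide present may also open the β-hydroxy ketone by retro-aldol cleavage or remove the isobutyryl group from C4. The fallback uses a small oxygen nucleophile and a neutral reductive opening. It sets out from 14 and comes back at 16. Nucleophilic epoxidation of the C5–C6 enone arm (t-BuOOH, DBU, CH2Cl2, 0 °C; Weitz–Scheffer type) gives the epoxy ketone F5. Its Cα–O bond is then cleaved with SmI2 in THF/MeOH at −78 °C to give 16.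

Step 12. The quinone methide may be captured at the methyl-bearing C6 or at an enol oxygen of 18, or may condense with itself, and the liberated amine may remove the isobutyryl group from C4 in an aromatisation-driven retro-Claisen cleavage. The fallback reverses the roles of the two rings. It sets out from 18 (with 20 as partner) and comes back at 23. Aminomethylation of C2 of 18 with dimethylmethylideneammonium iodide in CH2Cl2 at 0 °C gives the ring A Mannich base F6. Gentle warming of F6 with 20 in MeCN expels dimethylamine to give the 2-methylidene trione F7. The single free aromatic carbon of 20 adds to F7 in a conjugate addition to give 23.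

Further compounds
F1 | step 5 | 5-methyl-2-methylidenehex-4-enal | C=C(CC=C(C)C)C=O
F2 | step 5 | (1R)-2,2-diethoxy-5-methyl-1-(3-methylbut-2-en-1-yl)-4-[tri(propan-2-yl)silyloxy]cyclohex-3-ene-1-carbaldehyde (methyl epimers) | CC(C)[Si](C(C)C)(C(C)C)OC1=CC(OCC)(OCC)[C@@](CC=C(C)C)(C=O)CC1C
F3 | step 5 | (1S)-2-ethoxy-5-methyl-1-(3-methylbut-2-en-1-yl)-4-oxocyclohex-2-ene-1-carbaldehyde (methyl epimers) | O=C1C=C(OCC)[C@@](CC=C(C)C)(C=O)CC1C
F4 | step 5 | (4R)-3-ethoxy-4-(1-hydroxy-2-methylpropyl)-6-methyl-4-(3-methylbut-2-en-1-yl)cyclohex-2-en-1-one (carbinol and C6 epimers) | O=C1C=C(OCC)[C@@](CC=C(C)C)(C(O)C(C)C)CC1C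
F5 | step 7 | (5S)-4-ethoxy-1-methyl-5-(3-methylbut-2-en-1-yl)-5-(2-methylpropanoyl)-7-oxabicyclo[4.1.0]hept-3-en-2-one (epoxide diastereomers) | O=C1C=C(OCC)[C@@](CC=C(C)C)(C(=O)C(C)C)C2OC12C
F6 | step 12 | (4S)-2-[(dimethylamino)methyl]-3,5-dihydroxy-6-methyl-4-(3-methylbut-2-en-1-yl)-4-(2-methylpropanoyl)cyclohexa-2,5-dien-1-one | O=C1C(CN(C)C)=C(O)[C@@](CC=C(C)C)(C(=O)C(C)C)C(O)=C1C
F7 | step 12 | (4R)-5-hydroxy-6-methyl-2-methylidene-4-(3-methylbut-2-en-1-yl)-4-(2-methylpropanoyl)cyclohex-5-ene-1,3-dione | O=C1C(=C)C(=O)[C@@](CC=C(C)C)(C(=O)C(C)C)C(O)=C1C
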